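**The problem**

Target 22 is a single cyclohexanone ring in which five of the six ring carbons carry oxygen. The ring is numbered C1 (quaternary carbinol bearing the exocyclic C7H2OBz), C2 (ketone), C3 (CH2), C4 (CHOH), C5 (CHOBz) and C6 (CHOH). Four stereocentres must be set: C1 (S), C6 (S), C5 (R) and C4 (R); O1 and O6 are cis, O5 is trans to O6, and O4 is cis to O5. C1 and C6 form a cis-diol that maps onto C2/C3 of a tetrose; once tied in a dioxolane, C6 can direct C5, and C5 can direct C4 if both oxygens arrive in one metal-bridged event. The quaternary centre C1 cannot be corrected later, so it should be fixed early by a structural constraint and not by a face selectivity at a hindered ketone. The β-hydroxy ketone (C2/C4) dehydrates with base or hot acid, the C5 benzoate sits between two free hydroxyls and migrates under base, and only one of three secondary hydroxyls may be acylated; the ketone is therefore best unveiled last, under acid. The enabling feature is the C4–C5 bond: two adjacent, cis-oxygenated methines with only the C3 methylene between C4 and the C2 carbonyl, so that in the open chain C4 and C5 are both aldehyde carbons and the ring can be closed by reductive union of two like-polarised carbonyl carbons.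

**Retrosynthesis**

22 from 21, and 21 from 19 and 10. The last operation is hydrolytic: in 21 the C2 ketone is a dioxolane and the C1/C6 diol an acetonide, so the β-hydroxy ketone appears only at the end and under acid. The C5–O acyl bond is cut next, back to diol 19 and benzoyl chloride 10. The C5 ester must come after ring closure, because an acyloxy group α to an aldehyde would be cleaved by the reductant of the key step. The forward reaction has to distinguish O5 from O4; in 19 O5 is equatorial and O4 axial, which a tin acetal can read.

19 from 18. The C4–C5 bond is cut to dialdehyde 18. Against the neighbouring ring bonds (C3–C4 by aldol, C1–C6 or C1–C2 at the quaternary carbon) this is the only bond flanked by two secondary, cis-oxygenated carbons, and cutting it removes the ring and two stereocentres at once. The forward reaction must give the cis diol, place it anti to O6, and leave the benzoate, the ketals and the α-oxygen at C6 alone.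

18 from 16, 15 and 14. Both aldehydes are functional-group changes: C4 comes from the terminal alkene of an allyl group (16), C5 from a primary alcohol (15, silyl-protected in 14). The aldehydes are made last because 18 is both an α-alkoxy and a β,β-dialkoxy aldehyde. An allyl group is the simplest carrier of C3 and C4.

14 from 13, and 13 from 11. The dioxolane is traced to ketone 13, and 13 to the cyclic hemiketal 11 by capture of its open-chain tautomer 12 as the C5 silyl ether. The hemiketal is the point at which the two primary oxygens are told apart by structure: O5 is in the ring, O7 is free and takes the benzoate.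

11 from 9, and 9 from 7 and 8. The C2–C3 bond is cut to lactone 7 and allylmagnesium bromide 8. Addition to a lactone delivers C2 at the ketone oxidation level in one step, and the hemiketal 9 stops a second addition. The benzoate (10) goes on after the Grignard step.

7 from 6, and 6 from 4 and 5. The C1–C7 bond is cut to lactol 4 and formaldehyde 5 (aldol at the carbon α to the masked aldehyde); lactol 6 is then oxidised to 7. The configuration at C1 is dictated by the cis ring fusion of the lactol, which is what the quaternary centre asks for.

4 from 2 and 1. The tetrose acetonide 4 comes from L-arabinose 1 by acetonation of the cis-3,4-diol (2) and loss of C1 by glycol cleavage (via formate 3). Arabinose C3 and C4 become C1 and C6 of the target with the correct absolute configuration.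

**Roads not taken**

Alternative 1: The cut is C1–C7. A fully formed, protected ring with a ketone at C1 would take up the methylene of dimethylsulfoxonium methylide (Me3S(O)I, NaH) and close to spiro-oxirane A1, whose oxygen becomes the C1 hydroxyl; benzoate would later open the oxirane at C7.
- Merits: the branch carbon and the tertiary oxygen arrive in one step, the C4–C6 triad could be taken from a cyclitol, and C5 is already singled out by its own protecting group, so no late regiochemical question arises.
- Weak points: the configuration at C1 rests on a face selectivity at a ketone flanked by a ketal carbon and a silyloxy carbon. Under the basic ylide conditions enolisation toward C6 opens a path to loss of the C5 oxygen. Four differently protected oxygens around a 1,2-dicarbonyl pattern mean a long protecting-group sequence. The ring itself is not made by this step.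
- Comparison: A1 is better than the chosen plan on C5 differentiation and avoids a fragile dialdehyde. The chosen plan sets against this ring closure with two stereocentres in one step and a C1 configuration secured by ring fusion.

Alternative 2: The cut is C1–C6, paid for with the C4–O bond. A lactone would be converted with KN(SiMe3)2 and Me3SiCl into its silyl ketene acetal, which rearranges on warming (Ireland–Claisen, boat transition state) to cyclohexenecarboxylic acid A2, with C4=C5 as an alkene and C7 as a carboxyl group.
- Merits: a pericyclic C–C bond formation at the quaternary carbon under mild, non-reductive conditions, with C1 and C6 set together by chirality transfer.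
- Weak points: after A2 the carboxyl must be reduced and benzoylated, the alkene dihydroxylated (which leaves the same O4/O5 differentiation as in the chosen plan), the C2 silyl ether removed and oxidised in the presence of O4, and a benzyl ether on the tertiary O1 and a tert-butyl ether on O6 cleaved. The lactone with its enol ether also needs its own asymmetric synthesis, and the boat transition state is a less secure source of configuration.
- Comparison: A2 is stronger in how the quaternary C–C bond is made. The chosen plan sets against this the correct oxidation levels at C2, C4, C5 and C7 directly after ring closure and a chiral-pool origin of C1 and C6.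

Alternative 3: The cut is C3–C4 (intramolecular aldol). Hg(OCOCF3)2 (divalent mercury) in aqueous acetone would hydrate the exocyclic enol ether of a C4-branched hex-5-enopyranoside; loss of methanol and aldol closure of the mercury enolate onto the freed aldehyde would give A3, the 6-O-benzyl ether of the target.
- Merits: the β-hydroxy ketone is delivered in its final oxidation state, both benzoates are already in place, and one hydrogenolysis finishes the synthesis. No ketal has to be made or removed and no late regioselective acylation is needed. The usual preference for the new hydroxyl trans to the oxygen on the carbon that becomes C6 fits the target. In the endgame this road is at least as good as the chosen one.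
- Weak points: the substrate is a pyranoside with a tertiary alcohol and a benzoyloxymethyl branch at the sugar C4. This needs oxidation, a face-selective one-carbon addition and an elimination to the enol ether next to a base-sensitive benzoate. Mercury is used, and the β-hydroxy ketone can eliminate under the Lewis-acidic conditions. Only one stereocentre is made in the key step.
- Comparison: the chosen plan sets against this a short, mercury-free access to its cyclisation substrate, with the quaternary centre from a one-step aldol fixed by ring fusion, and two stereocentres from the ring closure.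

Key step: step 12

Remark on the chemistry: the hemiacetal or hemiketal carbon of 2, 4, 6, 9 and 11 and the ozonide carbon of 17 are formed as epimer mixtures and are left undefined in the SMILES, since each is destroyed before the key step.

Step 1
Reactants: 1 L-arabinose
Product: 2 3,4-O-isopropylidene-L-arabinopyranose
Conditions: 2,2-dimethoxypropane (about 1 equiv), TsOH (cat.), DMF, rt
Reagents that add atoms: 2,2-dimethoxypropane, COC(C)(C)OC
Why: Kinetic acid-catalysed transacetalisation takes the cis-3,4-diol of the pyranose as a dioxolane; no stereocentre is made.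

Step 2
Reactants: 2 3,4-O-isopropylidene-L-arabinopyranose
Product: 4 2,3-O-isopropylidene-L-erythrofuranose, via 4-O-formyl-2,3-O-isopropylidene-L-erythrose 3 (not isolated)
Conditions: NaIO4, H2O, 0 °C → rt; then Na2CO3
Reagents that add atoms: none
Why: Periodate glycol cleavage (Malaprade) of the only free vicinal diol cuts C1–C2; the formate left on O5 is hydrolysed by mild base and the hydroxy aldehyde closes to the lactol, the two remaining stereocentres being untouched.

Step 3
Reactants: 4 2,3-O-isopropylidene-L-erythrofuranose; 5 formaldehyde
Product: 6 2-C-(hydroxymethyl)-2,3-O-isopropylidene-L-erythrofuranose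
Conditions: 37% aq. HCHO, K2CO3, MeOH, 65 °C
Reagents that add atoms: none
Why: Crossed aldol of the enolisable open-chain aldehyde with formaldehyde, a known hydroxymethylation of 2,3-O-isopropylidene lactols. The quaternary centre (target C1) is fixed because formaldehyde adds anti to the C6 substituent and only that epimer, with the formyl carbon cis to C5, can re-close to the cis-fused lactol, which also shields the aldehyde from Cannizzaro reduction.

Step 4
Reactants: 6 2-C-(hydroxymethyl)-2,3-O-isopropylidene-L-erythrofuranose
Product: 7 2-C-(hydroxymethyl)-2,3-O-isopropylidene-L-erythrono-1,4-lactone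
Conditions: Br2, BaCO3, H2O, rt
Reagents that add atoms: none
Why: Bromine-water oxidation of an aldose lactol to the aldonolactone; only the hemiacetal is oxidised, and the carbonate buffer protects the acetonide.

Step 5
Reactants: 7 2-C-(hydroxymethyl)-2,3-O-isopropylidene-L-erythrono-1,4-lactone; 8 allylmagnesium bromide
Product: 9 1-C-allyl-2-C-(hydroxymethyl)-2,3-O-isopropylidene-L-erythrofuranose
Conditions: 8 (2.3 equiv), THF, −78 °C; NH4Cl quench at −78 °C
Reagents that add atoms: none
Why: Grignard addition to a lactone stopped at the hemiketal: one equivalent deprotonates O7, the next adds to the carbonyl, and the magnesium hemiketal alkoxide is stable at −78 °C until quench. The new anomeric centre is lost later.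

Step 6
Reactants: 9 1-C-allyl-2-C-(hydroxymethyl)-2,3-O-isopropylidene-L-erythrofuranose; 10 benzoyl chloride
Product: 11 1-C-allyl-2-C-(benzoyloxymethyl)-2,3-O-isopropylidene-L-erythrofuranose
Conditions: 10 (1.05 equiv), pyridine, CH2Cl2, 0 °C
Reagents that add atoms: none
Why: Acylation of the only free primary hydroxyl with one equivalent at 0 °C; the tertiary hemiketal hydroxyl does not compete and O5 is locked in the ring, so O7 and O5 are told apart by structure.

Step 7
Reactants: 11 1-C-allyl-2-C-(benzoyloxymethyl)-2,3-O-isopropylidene-L-erythrofuranose
Product: 13 [(4S,5S)-4-(but-3-enoyl)-5-(tert-butyldimethylsilyloxymethyl)-2,2-dimethyl-1,3-dioxolan-4-yl]methyl benzoate, via open-chain hydroxy ketone 12 (not isolated)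
Conditions: TBSCl, imidazole, DMAP (cat.), DMF, rt → 40 °C
Reagents that add atoms: tert-butyldimethylsilyl chloride, CC(C)(C)[Si](C)(C)Cl
Why: Silylative opening of a lactol through ring–chain tautomerism: imidazole equilibrates 11 with 12 and the silyl chloride captures the primary alcohol of 12, while the tertiary hemiketal hydroxyl of 11 is too hindered to be silylated.

Step 8
Reactants: 13 [(4S,5S)-4-(but-3-enoyl)-5-(tert-butyldimethylsilyloxymethyl)-2,2-dimethyl-1,3-dioxolan-4-yl]methyl benzoate
Product: 14 [(4S,5S)-4-(2-allyl-1,3-dioxolan-2-yl)-5-(tert-butyldimethylsilyloxymethyl)-2,2-dimethyl-1,3-dioxolan-4-yl]methyl benzoate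
Conditions: (TMSOCH2)2, TMSOTf (cat.), CH2Cl2, −78 → −20 °C; pyridine quench
Reagents that add atoms: 1,2-bis(trimethylsilyloxy)ethane, C[Si](C)(C)OCCO[Si](C)(C)C
Why: Noyori ketalisation is aprotic and cold, which should keep the β,γ-alkene out of conjugation and leave acetonide, silyl ether and benzoate intact; formation of hexamethyldisiloxane drives it.

Step 9
Reactants: 14 [(4S,5S)-4-(2-allyl-1,3-dioxolan-2-yl)-5-(tert-butyldimethylsilyloxymethyl)-2,2-dimethyl-1,3-dioxolan-4-yl]methyl benzoate
Product: 15 [(4S,5S)-4-(2-allyl-1,3-dioxolan-2-yl)-5-(hydroxymethyl)-2,2-dimethyl-1,3-dioxolan-4-yl]methyl benzoate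
Conditions: HF·pyridine, pyridine, THF, 0 °C → rt
Reagents that add atoms: none
Why: Fluoride cleavage of a primary silyl ether under buffered, non-basic conditions, so the C7 benzoate cannot migrate and the two ketals are not touched.

Step 10
Reactants: 15 [(4S,5S)-4-(2-allyl-1,3-dioxolan-2-yl)-5-(hydroxymethyl)-2,2-dimethyl-1,3-dioxolan-4-yl]methyl benzoate
Product: 16 [(4S,5R)-4-(2-allyl-1,3-dioxolan-2-yl)-5-formyl-2,2-dimethyl-1,3-dioxolan-4-yl]methyl benzoate
Conditions: Dess–Martin periodinane, CH2Cl2, 0 °C → rt
Reagents that add atoms: none
Why: Dess–Martin oxidation of the primary alcohol under neutral conditions, chosen to avoid epimerisation at C6 of the α-alkoxy aldehyde.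

Step 11
Reactants: 16 [(4S,5R)-4-(2-allyl-1,3-dioxolan-2-yl)-5-formyl-2,2-dimethyl-1,3-dioxolan-4-yl]methyl benzoate
Product: 18 [(4S,5R)-5-formyl-2,2-dimethyl-4-[2-(2-oxoethyl)-1,3-dioxolan-2-yl]-1,3-dioxolan-4-yl]methyl benzoate, via secondary ozonide 17 (not isolated)
Conditions: O3, CH2Cl2, −78 °C; then PPh3, −78 °C → rt; used crude
Reagents that add atoms: ozone, [O-][O+]=O
Why: Ozonolysis of the terminal alkene; in CH2Cl2 the 1,2,4-trioxolane 17 forms and triphenylphosphine reduces it to the aldehyde and formaldehyde. The neutral work-up matters because 18 is an α-alkoxy and a β,β-dialkoxy aldehyde.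

Step 12
Reactants: 18 [(4S,5R)-5-formyl-2,2-dimethyl-4-[2-(2-oxoethyl)-1,3-dioxolan-2-yl]-1,3-dioxolan-4-yl]methyl benzoate
Product: 19 pinacol diol: cyclohexane with C1/C6 acetonide, C2 ethylene ketal, C7 benzoate and free cis-4,5-diol on the face of C7 (opposite to O1 and O6)
Conditions: SmI2 (3 equiv, 0.1 M in THF), t-BuOH (3 equiv), THF, −78 °C → rt
Reagents that add atoms: none
Why: SmI2 (divalent samarium) transfers one electron to an aldehyde to give a ketyl, which adds to the carbon of the second, samarium-bound aldehyde; a second electron and protonation by tert-butanol give the diol. The closest known reaction type is the SmI2-promoted pinacol carbocyclisation of sugar-derived 1,6-dialdehydes to cis-diol cyclitols. The cyclohexane closes by 6-exo-trig attack of the ketyl carbon on the other C=O, cis-fused to the dioxolane. C4 and C5 are formed together, and trivalent samarium bridging the two oxygens in the bond-forming transition state should make the diol cis. The face is set at C5: the C5–O bond turns away from the α-oxygen O6 held in the acetonide, so O5, and with it O4, should end trans to O6 and O1. The step needs the aldehydes to react before anything else; the ketone is a dioxolane, the only ester is on C7 and not α to a carbonyl, and no acyloxy group is α to either aldehyde, so reductive C–O cleavage has no easy path. Loss of O6 by β-elimination after over-reduction at C5 is the competing path, which low temperature, the proton source and fast six-ring coupling should suppress.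

Step 13
Reactants: 19 pinacol diol; 10 benzoyl chloride
Product: 21 5-O-benzoate of 19, via 4,5-O-dibutylstannylene acetal 20 (not isolated)
Conditions: Bu2SnO, toluene, reflux (−H2O); then 10 (1.05 equiv), 0 °C → rt
Reagents that add atoms: none
Why: Stannylene-acetal activation of a cis-1,2-diol raises the nucleophilicity of the equatorial oxygen; in the chair that keeps C7 equatorial O5 is equatorial and O4 axial, so one equivalent of benzoyl chloride should acylate O5. No stereocentre changes.

Step 14
Reactants: 21 5-O-benzoate of 19
Product: 22 CNP0127041.1, [(1S,2S,3R,4R)-3-benzoyloxy-1,2,4-trihydroxy-6-oxocyclohexyl]methyl benzoate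
Conditions: TFA/H2O (4:1), 0 °C → rt
Reagents that add atoms: water, O
Why: Acid-catalysed hydrolysis of the acetonide and the dioxolane; benzoates survive aqueous acid, and the absence of base protects the β-hydroxy ketone from elimination and the C5 benzoate from migration.

Compound list

1 | L-arabinose | O=C[C@H](O)[C@@H](O)[C@@H](O)CO | starting material
2 | 3,4-O-isopropylidene-L-arabinopyranose | OC1OC[C@@H]2OC(C)(C)O[C@@H]2[C@H]1O | intermediate
3 | 4-O-formyl-2,3-O-isopropylidene-L-erythrose (not isolated) | O=COC[C@@H]1OC(C)(C)O[C@@H]1C=O | intermediate
4 | 2,3-O-isopropylidene-L-erythrofuranose | OC1OC[C@@H]2OC(C)(C)O[C@H]12 | intermediate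
5 | formaldehyde | C=O | starting material
6 | 2-C-(hydroxymethyl)-2,3-O-isopropylidene-L-erythrofuranose | OC1OC[C@@H]2OC(C)(C)O[C@]12CO | intermediate
7 | 2-C-(hydroxymethyl)-2,3-O-isopropylidene-L-erythrono-1,4-lactone | O=C1OC[C@@H]2OC(C)(C)O[C@]12CO | intermediate
8 | allylmagnesium bromide | C=CC[Mg]Br | starting material
9 | 1-C-allyl-2-C-(hydroxymethyl)-2,3-O-isopropylidene-L-erythrofuranose (cyclic hemiketal) | OC1(CC=C)OC[C@@H]2OC(C)(C)O[C@]12CO | intermediate
10 | benzoyl chloride | O=C(Cl)c1ccccc1 | starting material
11 | 1-C-allyl-2-C-(benzoyloxymethyl)-2,3-O-isopropylidene-L-erythrofuranose (cyclic hemiketal) | OC1(CC=C)OC[C@@H]2OC(C)(C)O[C@]12COC(=O)c1ccccc1 | intermediate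
12 | [(4S,5S)-4-(but-3-enoyl)-5-(hydroxymethyl)-2,2-dimethyl-1,3-dioxolan-4-yl]methyl benzoate, open-chain tautomer of 11 (not isolated) | O=C(OC[C@@]1(OC(C)(C)O[C@H]1CO)C(=O)CC=C)c1ccccc1 | intermediate
13 | [(4S,5S)-4-(but-3-enoyl)-5-(tert-butyldimethylsilyloxymethyl)-2,2-dimethyl-1,3-dioxolan-4-yl]methyl benzoate | O=C(OC[C@@]1(OC(C)(C)O[C@H]1CO[Si](C)(C)C(C)(C)C)C(=O)CC=C)c1ccccc1 | intermediate
14 | [(4S,5S)-4-(2-allyl-1,3-dioxolan-2-yl)-5-(tert-butyldimethylsilyloxymethyl)-2,2-dimethyl-1,3-dioxolan-4-yl]methyl benzoate | O=C(OC[C@@]1(OC(C)(C)O[C@H]1CO[Si](C)(C)C(C)(C)C)C2(CC=C)OCCO2)c1ccccc1 | intermediate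
15 | [(4S,5S)-4-(2-allyl-1,3-dioxolan-2-yl)-5-(hydroxymethyl)-2,2-dimethyl-1,3-dioxolan-4-yl]methyl benzoate | O=C(OC[C@@]1(OC(C)(C)O[C@H]1CO)C2(CC=C)OCCO2)c1ccccc1 | intermediate
16 | [(4S,5R)-4-(2-allyl-1,3-dioxolan-2-yl)-5-formyl-2,2-dimethyl-1,3-dioxolan-4-yl]methyl benzoate | O=C(OC[C@@]1(OC(C)(C)O[C@H]1C=O)C2(CC=C)OCCO2)c1ccccc1 | intermediate
17 | secondary ozonide (1,2,4-trioxolane) of 16 (not isolated) | O=C(OC[C@@]1(OC(C)(C)O[C@H]1C=O)C2(CC3OCOO3)OCCO2)c1ccccc1 | intermediate
18 | [(4S,5R)-5-formyl-2,2-dimethyl-4-[2-(2-oxoethyl)-1,3-dioxolan-2-yl]-1,3-dioxolan-4-yl]methyl benzoate (C4,C5-dialdehyde) | O=C(OC[C@@]1(OC(C)(C)O[C@H]1C=O)C2(CC=O)OCCO2)c1ccccc1 | intermediate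
19 | pinacol diol: C1/C6 acetonide, C2 ethylene ketal, C7 benzoate, cis-4,5-diol trans to O6 | O=C(OC[C@]12OC(C)(C)O[C@H]1[C@H](O)[C@H](O)CC23OCCO3)c1ccccc1 | intermediate
20 | 4,5-O-dibutylstannylene acetal of 19 (not isolated) | O=C(OC[C@]12OC(C)(C)O[C@H]1[C@H](O[Sn]3(CCCC)CCCC)[C@H](O3)CC24OCCO4)c1ccccc1 | intermediate
21 | 5-O-benzoate of 19 | O=C(OC[C@]12OC(C)(C)O[C@H]1[C@H](OC(=O)c3ccccc3)[C@H](O)CC24OCCO4)c1ccccc1 | intermediate
22 | CNP0127041.1, [(1S,2S,3R,4R)-3-benzoyloxy-1,2,4-trihydroxy-6-oxocyclohexyl]methyl benzoate | O=C(OC[C@@]1(O)C(=O)C[C@@H](O)[C@@H](OC(=O)c2ccccc2)[C@@H]1O)c1ccccc1 | target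

Total step count: 14. Longest linear sequence: 14 steps (1 to 22).

Least certain steps

Step 12 (key step). Most likely failures: poor facial selectivity, because only the C5 aldehyde has an α-oxygen to steer the coupling; loss of O6 by β-elimination if the C5 ketyl is reduced further before it couples; and opening of the dioxolane by elimination from the β,β-dialkoxy aldehyde, or epimerisation at C6, before the coupling starts. Fallback, from 16 back to 19: Wittig methylenation (Ph3P=CH2, THF, −78 °C) converts the C5 aldehyde into a vinyl group, giving the diene, the 5-vinyl analogue of 16 F1. Ring-closing metathesis with the second-generation Grubbs catalyst in CH2Cl2 forms the same C4–C5 bond as an alkene, giving the cis-fused cyclohexene F2. OsO4 (cat.) with N-methylmorpholine N-oxide should then add both hydroxyls anti to the allylic oxygen O6 and the dioxolane, which gives 19.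

Step 7. Most likely failures: the silylation stalls because the closed hemiketal dominates and opens slowly, or the base moves the β,γ-double bond of the open ketone into conjugation. Fallback, from 11 back to 13: NaBH4 in MeOH at 0 °C reduces the small open-chain fraction and drains the equilibrium to the open-chain diol (C2 epimers) F3. TBSCl and imidazole at 0 °C silylate only the primary hydroxyl, giving the C2 carbinol silyl ether F4. Dess–Martin oxidation of the hindered secondary alcohol then gives 13.

Step 8. Most likely failures: slow ketalisation of a ketone that is next to a quaternary, oxygen-bearing carbon; pushing the temperature then risks silyl or acetonide scrambling by the silyl triflate and migration of the alkene. Fallback, from 13 to 14: build the dioxolane from the carbonyl oxygen instead of replacing it, by BF3·OEt2-catalysed addition of oxirane to the ketone in CH2Cl2 at 0 °C. The carbonyl oxygen opens the activated epoxide and the alkoxide closes onto the resulting oxocarbenium ion, so no crowded tetrahedral intermediate has to lose a leaving group. This makes 14 directly (no new compound, F0).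

Step 13. Most likely failure: poor regioselectivity if the cis-fused acetonide distorts the chair so that O4 and O5 are not clearly axial and equatorial, or acylation at O4 because it is the less crowded oxygen. Fallback, from 19 to 22: trimethyl orthoacetate with camphorsulfonic acid (cat.) ties the diol as the cyclic 4,5-orthoacetate F5. Brief aqueous acetic acid opens it to the axial ester, the 4-O-acetate F6, leaving O5 free. Benzoyl chloride, pyridine and DMAP then give the 4-O-acetyl-5-O-benzoate F7. Methanolic HCl at 0 °C removes the acetate much faster than the benzoates and, after dilution with water, also the acetonide and the dioxolane, to reach 22.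

Step 14. Most likely failures: the dioxolane, next to an oxygenated quaternary carbon, hydrolyses slowly, and the acid strength then needed promotes dehydration of the β-hydroxy ketone to the enone or acid-catalysed benzoate migration. Fallback, from 21 to 22: ethane-1,2-dithiol and BF3·OEt2 in CH2Cl2 exchange the dioxolane for a dithiolane without water and strip the acetonide, giving the 2,2-(ethylenedithio) triol F8, in which no ketone is present to dehydrate. MeI and CaCO3 in aqueous MeCN then release the ketone by S-alkylation and hydrolysis at neutral pH, giving 22.

Further compounds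

F1 | step 12 | [(4S,5S)-4-(2-allyl-1,3-dioxolan-2-yl)-2,2-dimethyl-5-vinyl-1,3-dioxolan-4-yl]methyl benzoate | O=C(OC[C@@]1(OC(C)(C)O[C@H]1C=C)C2(CC=C)OCCO2)c1ccccc1
F2 | step 12 | cis-fused cyclohex-4-ene: C1/C6 acetonide, C2 ethylene ketal, C7 benzoate | O=C(OC[C@]12OC(C)(C)O[C@H]1C=CCC23OCCO3)c1ccccc1
F3 | step 7 | open-chain diol: C2 carbinol (both epimers) and C5 primary alcohol, C1/C6 acetonide, C7 benzoate | O=C(OC[C@@]1(OC(C)(C)O[C@H]1CO)C(O)CC=C)c1ccccc1
F4 | step 7 | 5-O-tert-butyldimethylsilyl ether of F3 | O=C(OC[C@@]1(OC(C)(C)O[C@H]1CO[Si](C)(C)C(C)(C)C)C(O)CC=C)c1ccccc1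
F0 | step 8 | none | none
F5 | step 13 | 4,5-O-(1-methoxyethylidene) orthoester of 19 | O=C(OC[C@]12OC(C)(C)O[C@H]1[C@H](OC3(C)OC)[C@H](O3)CC24OCCO4)c1ccccc1
F6 | step 13 | 4-O-acetate of 19 | O=C(OC[C@]12OC(C)(C)O[C@H]1[C@H](O)[C@H](OC(C)=O)CC23OCCO3)c1ccccc1
F7 | step 13 | 4-O-acetyl-5-O-benzoate of 19 | O=C(OC[C@]12OC(C)(C)O[C@H]1[C@H](OC(=O)c3ccccc3)[C@H](OC(C)=O)CC24OCCO4)c1ccccc1
F8 | step 14 | 1,3-dithiolane at C2 of the target (1,4,6-triol, 5,7-dibenzoate) | O=C(OC[C@@]1(O)C2(SCCS2)C[C@@H](O)[C@@H](OC(=O)c3ccccc3)[C@@H]1O)c1ccccc1
A1 | alternative 1 | C1 spiro-oxirane of the protected ring (C7 is the oxirane CH2) | C1O[C@@]12C(OC)(OC)C[C@@H](O[Si](C)(C)C(C)(C)C)[C@@H](OCc3ccc(OC)cc3)[C@@H]2O[Si](C)(C)C(C)(C)C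
A2 | alternative 2 | 1-benzyloxy-2-tert-butoxy-6-(tert-butyldimethylsilyloxy)cyclohex-3-ene-1-carboxylic acid | OC(=O)[C@@]1(OCc2ccccc2)[C@@H](O[Si](C)(C)C(C)(C)C)CC=C[C@@H]1OC(C)(C)C
A3 | alternative 3 | 6-O-benzyl ether of the target | O=C(OC[C@@]1(O)C(=O)C[C@@H](O)[C@@H](OC(=O)c2ccccc2)[C@@H]1OCc1ccccc1)c1ccccc1
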